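**Plan**

Numbering: tetralin C1 bears ring C, C2 and C3 bear the arms C2a and C3a, and C4 joins C4a of ring A (C4a to C8a). Ring B is C1–C4, C4a, C8a.
Enabling feature: C1–C2(C2a)–C3(C3a)–C4 is a succinic acid chain capped at each end by a veratryl carbon. The one extra bond, C1–C8a, joins one benzylic carbon to the ortho carbon of the other arene, so ring B is the closed form of the hexatriene C8a=C4a–C4=C3–C2=C1.
Cuts, in order: the two CH2O–CH3 ethers and the alcohol level of C2a/C3a (back to esters); the C3–C4 saturation; C1–C8a (retro-6π); then C1=C2 and C3=C4 (two Stobbe condensations), back to two veratraldehydes and diethyl succinate.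
Forward order: chain assembly, closure of an eight-membered auxiliary dilactone across C2a/C3a with threo-butane-2,3-diol, photochemical closure of ring B, hydrogenation, release of the auxiliary, reduction, methylation.
Stereochemistry: the diol centres differentiate the two helices of the twisted diene and the helix sets C1 in the photocyclisation. C3 comes from hydrogenation anti to the C1 aryl, and C2 from base equilibration against the fixed C1.

Key step: step 7

Assumption: after thermal equilibration the bridge made from the appropriate diol enantiomer is taken to favour the helical diastereomer with a positive C1=C2–C3=C4 torsion (P helix), the one that leads to (1R); one calibration run settles which enantiomer that is.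

**Step 1**
Reactants: 1 veratraldehyde; 2 diethyl succinate
Product: 3 (3E)-4-(3,4-dimethoxyphenyl)-3-(ethoxycarbonyl)but-3-enoic acid
Conditions: NaOEt, EtOH, reflux; then aq HCl
Reagents that add atoms: none
Why: Stobbe condensation of a succinic diester with an aromatic aldehyde, which reliably gives the E half-ester because the aryl group avoids the retained ester in the eliminative ring opening.

**Step 2**
Reactants: 3 (3E)-4-(3,4-dimethoxyphenyl)-3-(ethoxycarbonyl)but-3-enoic acid
Product: 4 diethyl (2E)-2-(3,4-dimethoxybenzylidene)succinate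
Conditions: EtOH, H2SO4 (cat.), reflux
Reagents that add atoms: ethanol (CCO)
Why: Fischer esterification restores the diester so that the remaining CH2 group can be enolised without a neighbouring carboxylate, and the E alkene is inert to these conditions.

**Step 3**
Reactants: 4 diethyl (2E)-2-(3,4-dimethoxybenzylidene)succinate; 1 veratraldehyde
Product: 6 (2E,3E)-2,3-bis(3,4-dimethoxybenzylidene)succinic acid, via monoethyl (E,E)-bis(veratrylidene)succinate 5 (not isolated)
Conditions: NaOEt, EtOH, reflux; then 2 M NaOH, reflux; then aq HCl; dark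
Reagents that add atoms: sodium hydroxide ([Na+].[OH-])
Why: A second Stobbe condensation at the remaining CH2 group followed by saponification in the same flask is the standard entry to (E,E)-bis(arylidene)succinic acids, each aryl group again ending trans to its own carboxyl group.

**Step 4**
Reactants: 6 (2E,3E)-2,3-bis(3,4-dimethoxybenzylidene)succinic acid
Product: 7 (3E,4E)-3,4-bis(3,4-dimethoxybenzylidene)oxolane-2,5-dione
Conditions: AcCl, 50 °C, dark
Reagents that add atoms: none
Why: Cyclodehydration of a 1,4-diacid with acetyl chloride is the classical fulgide preparation and leaves both E alkenes unchanged.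

**Step 5**
Reactants: 7 (3E,4E)-3,4-bis(3,4-dimethoxybenzylidene)oxolane-2,5-dione; 8 threo-butane-2,3-diol (enantiomer chosen for 1R in 12)
Product: 9 (2E,3E)-2,3-bis(3,4-dimethoxybenzylidene)succinic acid mono(threo-3-hydroxybutan-2-yl) ester
Conditions: 8 (4 equiv), DMAP (0.2 equiv), CH2Cl2, 25 °C, dark
Reagents that add atoms: none
Why: DMAP-catalysed alcoholysis of a cyclic anhydride, in which anhydride and diol each have a twofold axis so that only one monoester can form, while the excess of diol suppresses double acylation.

**Step 6**
Reactants: 9 (2E,3E)-2,3-bis(3,4-dimethoxybenzylidene)succinic acid mono(threo-3-hydroxybutan-2-yl) ester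
Product: 10 (6E,7E)-6,7-bis(3,4-dimethoxybenzylidene)-trans-2,3-dimethyl-1,4-dioxocane-5,8-dione (P helix)
Conditions: 2-methyl-6-nitrobenzoic anhydride (MNBA, 1.3 equiv), DMAP (3 equiv), CH2Cl2 (1 mM, slow addition of 9), 25 °C, dark; then toluene, 110 °C; SiO2 or crystallisation, M helix re-heated
Reagents that add atoms: none
Why: Shiina macrolactonisation, a method proven for eight-membered lactones, is helped here because the twisted diene holds C2a and C3a about 3 Å apart, close to the O···O distance of the gauche diol; heating then equilibrates the two helical diastereomers (atropisomers about C2–C3), so that the P form can be collected and the M form recycled.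

**Step 7**
Reactants: 10 (6E,7E)-6,7-bis(3,4-dimethoxybenzylidene)-trans-2,3-dimethyl-1,4-dioxocane-5,8-dione (P helix)
Product: 12 cyclic threo-butane-2,3-diyl (1R,2R)-1-(3,4-dimethoxyphenyl)-6,7-dimethoxy-1,2-dihydronaphthalene-2,3-dicarboxylate (1,2-cis), via (1S,8aR)-1,8a-dihydronaphthalene dilactone 11 (not isolated)
Conditions: hν (365 nm, Pyrex), Ar-sparged toluene (2 mM), 10 °C; then dark, 25 °C
Reagents that add atoms: none
Why: Excitation of the cross-conjugated dienoate lets the helical hexatriene C8a=C4a–C4=C3–C2=C1 close conrotatorily, forming C1–C8a and ring B (six-membered carbocycle, 6π electrocyclic mode) and giving 11 with H1 and H8a cis, since on the E alkenes the ring C aryl is the inner and H1 the outer substituent at C1 while H8a is inner at C8a. A thermal suprafacial [1,5]-hydrogen shift along C8a–C4a=C4–C3=C2 then carries H8a to the same face of C2, rearomatises ring A irreversibly and leaves the C1 aryl and the C2 carboxyl cis in 12. The closest known reaction type is the photocyclisation of (E,E)-bis(benzylidene)succinic anhydrides, imides and esters, including amino-alcohol-bridged amide esters, to 1-aryl-1,2-dihydronaphthalenes. C1 is controlled by the helix fixed in 10: with a positive C1=C2–C3=C4 torsion C8a lies over one face of C1 only and the inner aryl group is turned to the opposite face, which gives (1R), and the provisional (2R) centre follows from C1 through the two stereospecific pericyclic events. The step needs bonding at the ring A ortho carbon para to the C6 methoxy group, secured by the peri clash that the alternative closure would create between an OMe at C8 and the C1 aryl; it needs retention of the E,E geometry, served by long-wavelength light, low temperature and the irreversible hydrogen shift that drains the reactive isomer; and it needs exclusion of O2 so that 12 is not aromatised to the arylnaphthalene. Because diene and bridge share a twofold axis, either veratryl ring can act as ring A and both closures give the same 12.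

**Step 8**
Reactants: 12 cyclic threo-butane-2,3-diyl (1R,2R)-1-(3,4-dimethoxyphenyl)-6,7-dimethoxy-1,2-dihydronaphthalene-2,3-dicarboxylate
Product: 13 cyclic threo-butane-2,3-diyl (1R,2R,3S)-1-(3,4-dimethoxyphenyl)-6,7-dimethoxy-1,2,3,4-tetrahydronaphthalene-2,3-dicarboxylate (all-cis)
Conditions: H2 (4 atm), 10% Pd/C, EtOAc, 25 °C
Reagents that add atoms: none
Why: Heterogeneous catalytic hydrogenation of a cinnamate-type alkene should deliver H2 syn to the face that carries H1 and H2, opposite the C1 aryl and the C2 carboxyl, which sets C3 as (S), and saturating C3=C4 before any contact with base removes the double-bond migration pathway that could endanger C1.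

**Step 9**
Reactants: 13 cyclic threo-butane-2,3-diyl (1R,2R,3S)-1-(3,4-dimethoxyphenyl)-6,7-dimethoxy-1,2,3,4-tetrahydronaphthalene-2,3-dicarboxylate
Product: 14 dimethyl (1R,2S,3S)-1-(3,4-dimethoxyphenyl)-6,7-dimethoxy-1,2,3,4-tetrahydronaphthalene-2,3-dicarboxylate (1,2-trans and 2,3-trans)
Conditions: NaOMe (0.5 equiv), MeOH–THF, reflux, Ar
Reagents that add atoms: methanol (CO)
Why: Methoxide-catalysed transesterification releases the diol, and enolate equilibration of the two ester-bearing centres should converge on the all-equatorial trans,trans diester by inversion at C2, with the non-enolisable C1 as the fixed reference.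

**Step 10**
Reactants: 14 dimethyl (1R,2S,3S)-1-(3,4-dimethoxyphenyl)-6,7-dimethoxy-1,2,3,4-tetrahydronaphthalene-2,3-dicarboxylate
Product: 15 [(1R,2S,3S)-1-(3,4-dimethoxyphenyl)-6,7-dimethoxy-1,2,3,4-tetrahydronaphthalene-2,3-diyl]dimethanol
Conditions: LiAlH4, THF, 0 °C to 25 °C; Fieser work-up
Reagents that add atoms: none
Why: Hydride reduction of esters to primary alcohols is faster than enolisation, so the three stereocentres are carried through unchanged and the aryl methyl ethers are inert.

**Step 11**
Reactants: 15 [(1R,2S,3S)-1-(3,4-dimethoxyphenyl)-6,7-dimethoxy-1,2,3,4-tetrahydronaphthalene-2,3-diyl]dimethanol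
Product: 16 phyltetralin, (1R,2S,3S)-1-(3,4-dimethoxyphenyl)-6,7-dimethoxy-2,3-bis(methoxymethyl)-1,2,3,4-tetrahydronaphthalene
Conditions: NaH, MeI, THF, 0 °C to 25 °C
Reagents that add atoms: iodomethane (CI)
Why: Williamson ether synthesis on two unhindered primary alkoxides, with no acidic or electrophilic site elsewhere in the molecule.

**Compound list**

1 | veratraldehyde (3,4-dimethoxybenzaldehyde) | O=Cc1ccc(OC)c(OC)c1 | starting material
2 | diethyl succinate | CCOC(=O)CCC(=O)OCC | starting material
3 | (3E)-4-(3,4-dimethoxyphenyl)-3-(ethoxycarbonyl)but-3-enoic acid | CCOC(=O)/C(=C/c1ccc(OC)c(OC)c1)CC(=O)O | intermediate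
4 | diethyl (2E)-2-(3,4-dimethoxybenzylidene)succinate | CCOC(=O)/C(=C/c1ccc(OC)c(OC)c1)CC(=O)OCC | intermediate
5 | monoethyl (2E,3E)-2,3-bis(3,4-dimethoxybenzylidene)succinate | CCOC(=O)/C(=C/c1ccc(OC)c(OC)c1)/C(=C\c1ccc(OC)c(OC)c1)C(=O)O | intermediate
6 | (2E,3E)-2,3-bis(3,4-dimethoxybenzylidene)succinic acid | OC(=O)/C(=C/c1ccc(OC)c(OC)c1)/C(=C\c1ccc(OC)c(OC)c1)C(=O)O | intermediate
7 | (3E,4E)-3,4-bis(3,4-dimethoxybenzylidene)oxolane-2,5-dione | O=C1OC(=O)/C(=C/c2ccc(OC)c(OC)c2)/C1=C\c1ccc(OC)c(OC)c1 | intermediate
8 | threo-butane-2,3-diol (one enantiomer, drawn without its configuration here and in 9–13, F5 and F6) | CC(O)C(C)O | starting material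
9 | (2E,3E)-2,3-bis(3,4-dimethoxybenzylidene)succinic acid mono(threo-3-hydroxybutan-2-yl) ester | OC(=O)/C(=C/c1ccc(OC)c(OC)c1)/C(=C\c1ccc(OC)c(OC)c1)C(=O)OC(C)C(C)O | intermediate
10 | (6E,7E)-6,7-bis(3,4-dimethoxybenzylidene)-trans-2,3-dimethyl-1,4-dioxocane-5,8-dione, P-helical diastereomer | O=C1OC(C)C(C)OC(=O)/C(=C/c2ccc(OC)c(OC)c2)/C1=C\c1ccc(OC)c(OC)c1 | intermediate
11 | cyclic threo-butane-2,3-diyl (1S,8aR)-1-(3,4-dimethoxyphenyl)-6,7-dimethoxy-1,8a-dihydronaphthalene-2,3-dicarboxylate (H1 and H8a cis) | O=C1OC(C)C(C)OC(=O)C2=C1C=C3C=C(OC)C(OC)=C[C@H]3[C@H]2c4ccc(OC)c(OC)c4 | intermediate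
12 | cyclic threo-butane-2,3-diyl (1R,2R)-1-(3,4-dimethoxyphenyl)-6,7-dimethoxy-1,2-dihydronaphthalene-2,3-dicarboxylate (1,2-cis) | O=C1OC(C)C(C)OC(=O)[C@@H]2[C@H](c3ccc(OC)c(OC)c3)c3cc(OC)c(OC)cc3C=C12 | intermediate
13 | cyclic threo-butane-2,3-diyl (1R,2R,3S)-1-(3,4-dimethoxyphenyl)-6,7-dimethoxy-1,2,3,4-tetrahydronaphthalene-2,3-dicarboxylate (all-cis) | O=C1OC(C)C(C)OC(=O)[C@@H]2[C@H](c3ccc(OC)c(OC)c3)c3cc(OC)c(OC)cc3C[C@H]12 | intermediate
14 | dimethyl (1R,2S,3S)-1-(3,4-dimethoxyphenyl)-6,7-dimethoxy-1,2,3,4-tetrahydronaphthalene-2,3-dicarboxylate (all-trans) | COC(=O)[C@H]1Cc2cc(OC)c(OC)cc2[C@@H](c2ccc(OC)c(OC)c2)[C@@H]1C(=O)OC | intermediate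
15 | [(1R,2S,3S)-1-(3,4-dimethoxyphenyl)-6,7-dimethoxy-1,2,3,4-tetrahydronaphthalene-2,3-diyl]dimethanol | OC[C@H]1Cc2cc(OC)c(OC)cc2[C@@H](c2ccc(OC)c(OC)c2)[C@@H]1CO | intermediate
16 | phyltetralin | COC[C@H]1Cc2cc(OC)c(OC)cc2[C@@H](c2ccc(OC)c(OC)c2)[C@@H]1COC | target

Total step count: 11. Longest linear sequence: 11 steps, from veratraldehyde and diethyl succinate.

**Steps most likely to fail**

**Step 6.** Cyclodimerisation and oligomerisation may outrun closure, because in an eight-membered ring both ester groups must give up their preferred Z (s-trans) conformation. The activated half-ester may also revert to the anhydride.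

The fallback changes the tether to a longer, twofold-symmetric one with primary hydroxyl groups.
- It sets out from 7, which is opened with trans-2,2-dimethyl-1,3-dioxolane-4,5-dimethanol (enantiomer selected for 1R in F3) and catalytic DMAP to the hydroxy acid monoester F1.
- MNBA and DMAP at high dilution close it to the ten-membered dilactone F2, in which both esters can stay in the Z form. Its helical diastereomers are again equilibrated by heating and separated.
- Irradiation as in the main route should give the cis-dihydronaphthalene dilactone F3.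
- Hydrogenation over Pd/C should give the all-cis tetralin dilactone F4.
- Methanolysis with NaOMe in MeOH, with equilibration, comes back to the route at 14.

**Step 7.** Three processes may erode the result. E to Z isomerisation at the ring C arm would invert the sense at C1, bonding may occur at the ortho carbon flanked by OMe, and the product may undergo secondary photolysis.

The fallback forms the same C1–C8a bond in the ground state by a cationic route.
- It sets out from 10, which is treated with CF3SO3H in CH2Cl2 at 0 °C.
- Protonation at C2 gives the C1 benzylic cation, which is captured by C8a, the ring A carbon activated by the para methoxy group at C6. This Friedel–Crafts-type closure is known for acyclic 2,3-dibenzylidenesuccinates and gives 1,2-trans products.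
- In the P helix the bridge should hold C2a on the face opposite to the incoming aryl-bearing carbon, so the trans-dihydronaphthalene dilactone F5 with (1R,2S) is expected.
- Hydrogenation over Pd/C gives the all-trans tetralin dilactone F6.
- Methanolysis with NaOMe in MeOH comes back to the route at 14.

**Step 9.** Enolisation at the hindered C2 of the saturated diester may be slow, so that equilibration stalls at a mixture of C2 and C3 epimers.

The fallback corrects C2 before saturation and changes the type of reduction.
- It sets out from 12, in which H2 is both α to an ester and allylic.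
- NaOMe in MeOH at 25 °C under argon should cleave the bridge and epimerise C2 to give the trans-dihydronaphthalene dimethyl ester F7.
- Electron-transfer conjugate reduction with Mg in MeOH then saturates C3=C4. Only C3 is left to settle trans under the Mg(OMe)2 formed, and the sequence comes back to the route at 14.

**Further compounds**

F1 | step 6 | (2E,3E)-2,3-bis(3,4-dimethoxybenzylidene)succinic acid mono{[trans-5-(hydroxymethyl)-2,2-dimethyl-1,3-dioxolan-4-yl]methyl} ester (dioxolane drawn without its configuration in F1–F4) | OC(=O)/C(=C/c1ccc(OC)c(OC)c1)/C(=C\c1ccc(OC)c(OC)c1)C(=O)OCC1OC(C)(C)OC1CO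
F2 | step 6 | ten-membered cyclic (E,E)-bis(3,4-dimethoxybenzylidene)succinate of trans-2,2-dimethyl-1,3-dioxolane-4,5-dimethanol, P-helical diastereomer | O=C1OCC2OC(C)(C)OC2COC(=O)/C(=C/c2ccc(OC)c(OC)c2)/C1=C\c1ccc(OC)c(OC)c1
F3 | step 6 | cyclic (1R,2R)-1-(3,4-dimethoxyphenyl)-6,7-dimethoxy-1,2-dihydronaphthalene-2,3-dicarboxylate (1,2-cis) of the same dioxolane diol | O=C1OCC2OC(C)(C)OC2COC(=O)[C@@H]2[C@H](c3ccc(OC)c(OC)c3)c3cc(OC)c(OC)cc3C=C12
F4 | step 6 | cyclic (1R,2R,3S)-1-(3,4-dimethoxyphenyl)-6,7-dimethoxy-1,2,3,4-tetrahydronaphthalene-2,3-dicarboxylate (all-cis) of the same dioxolane diol | O=C1OCC2OC(C)(C)OC2COC(=O)[C@@H]2[C@H](c3ccc(OC)c(OC)c3)c3cc(OC)c(OC)cc3C[C@H]12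
F5 | step 7 | cyclic threo-butane-2,3-diyl (1R,2S)-1-(3,4-dimethoxyphenyl)-6,7-dimethoxy-1,2-dihydronaphthalene-2,3-dicarboxylate (1,2-trans) | O=C1OC(C)C(C)OC(=O)[C@H]2[C@H](c3ccc(OC)c(OC)c3)c3cc(OC)c(OC)cc3C=C12
F6 | step 7 | cyclic threo-butane-2,3-diyl (1R,2S,3S)-1-(3,4-dimethoxyphenyl)-6,7-dimethoxy-1,2,3,4-tetrahydronaphthalene-2,3-dicarboxylate (all-trans) | O=C1OC(C)C(C)OC(=O)[C@H]2[C@H](c3ccc(OC)c(OC)c3)c3cc(OC)c(OC)cc3C[C@H]12
F7 | step 9 | dimethyl (1R,2S)-1-(3,4-dimethoxyphenyl)-6,7-dimethoxy-1,2-dihydronaphthalene-2,3-dicarboxylate (1,2-trans) | COC(=O)C1=Cc2cc(OC)c(OC)cc2[C@@H](c2ccc(OC)c(OC)c2)[C@@H]1C(=O)OC
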